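**Assumption:** 2-C-methyl-D-ribono-1,4-lactone, 2-methylbut-1-en-3-yne and D-(−)-diisopropyl tartrate are taken as commercial; positions are given in germacrane numbering (C1–C15); TBS = tert-butyldimethylsilyl.

## Retrosynthetic overview

1. The last ring to close is the ten-membered carbocycle (a nine-membered ring counted through the 3,10-oxygen bridge), by ring-closing metathesis that forms the Z-C4=C5 olefin from a furanone-bound isopropenyl group and a propenyl group on C6.
2. The seco-diene comes from a C7–C8 zinc Barbier union of a furanone α-silyloxy aldehyde with an (R)-α-(bromomethyl)butenolide. This sets C7; C8 is expected to come out epimeric and is inverted by Mitsunobu esterification with isovaleric acid; C9 then goes from TBS ether to acetate.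
3. The furanone aldehyde comes from 2-C-methyl-D-ribono-1,4-lactone (supplies C9 and C10; its C4–C5 diol is the masked C8 aldehyde) and isopropenylacetylene, by acetylide addition and gold cycloisomerisation.
4. The bromobutenolide comes from (S,E)-hexa-1,4-dien-3-ol (Sharpless kinetic resolution) and 2-(bromomethyl)acrylic acid (from diethyl malonate), by esterification and RCM.
5. Ring order: 3(2H)-furanone, then butenolide (which becomes the α-methylene-γ-lactone in the Barbier step), then the medium ring.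

## Route

Step 1
Reactants: 1 diethyl malonate; 2 formaldehyde
Product: 3 diethyl 2,2-bis(hydroxymethyl)malonate
Conditions: 37% aq HCHO (2.0 equiv), KHCO3 (cat.), H2O, 25–30 °C
Reagents that add atoms: formaldehyde, C=O
Why: Base-catalysed double aldol-type hydroxymethylation of the doubly activated malonate CH2 takes up two equivalents of formaldehyde (one as reactant 2 and the second as the listed reagent), and no stereocentre is formed.

Step 2
Reactants: 3 diethyl 2,2-bis(hydroxymethyl)malonate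
Product: 4 2-(bromomethyl)prop-2-enoic acid
Conditions: 48% aq HBr, 85–90 °C, volatiles distilled off
Reagents that add atoms: hydrogen bromide, Br
Why: One-pot acidic ester hydrolysis, decarboxylation, β-elimination of water and OH-to-Br substitution give the bromomethyl acrylic acid.

Step 3
Reactants: 5 (E)-but-2-enal; 6 vinylmagnesium bromide
Product: 7 rac-(4E)-hexa-1,4-dien-3-ol
Conditions: THF, −78 → 0 °C; sat. aq NH4Cl
Reagents that add atoms: none
Why: Grignard 1,2-addition of the hard vinyl nucleophile to the enal gives the racemic bis-allylic alcohol.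

Step 4
Reactants: 7 rac-(4E)-hexa-1,4-dien-3-ol
Product: 8 (3S,4E)-hexa-1,4-dien-3-ol
Conditions: Ti(OiPr)4 (0.10 equiv), D-(−)-DIPT (0.15 equiv), t-BuOOH (0.6 equiv), 4 Å MS, CH2Cl2, −20 °C, stopped at ca. 55–60% conversion
Reagents that add atoms: none
Why: Sharpless kinetic resolution; with D-(−)-tartrate the (R)-alcohol is epoxidised fast at its E-propenyl double bond to the erythro epoxy alcohol, so the (S)-alcohol is recovered in high ee.

Step 5
Reactants: 8 (3S,4E)-hexa-1,4-dien-3-ol; 4 2-(bromomethyl)prop-2-enoic acid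
Product: 9 (3S,4E)-hexa-1,4-dien-3-yl 2-(bromomethyl)prop-2-enoate
Conditions: DCC (1.1 equiv), DMAP (0.05 equiv), CH2Cl2, −20 → 0 °C
Reagents that add atoms: none
Why: Steglich esterification acylates the carbinol oxygen with retention; low temperature and little DMAP spare the allylic bromide.

Step 6
Reactants: 9 (3S,4E)-hexa-1,4-dien-3-yl 2-(bromomethyl)prop-2-enoate
Product: 10 (5R)-3-(bromomethyl)-5-[(1E)-prop-1-en-1-yl]furan-2(5H)-one
Conditions: Grubbs II (5 mol %), CH2Cl2 (5 mM), 40 °C, Ar sparge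
Reagents that add atoms: none
Why: Ring-closing metathesis; ruthenium loads at the terminal vinyl group and closes onto the acrylate olefin to give the butenolide, while the slower propenyl group stays as a substituent and the stereocentre is untouched (the descriptor changes from S to R only through CIP priorities).

Step 7
Reactants: 11 2-C-methyl-D-ribono-1,4-lactone [(3R,4R,5R)-3,4-dihydroxy-5-(hydroxymethyl)-3-methyloxolan-2-one]
Product: 12 (3R,4R,5R)-4-(TBSO)-5-(TBSOCH2)-3-hydroxy-3-methyloxolan-2-one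
Conditions: TBSCl (2.5 equiv), imidazole (5 equiv), DMF, 40 °C
Reagents that add atoms: tert-butyldimethylsilyl chloride, CC(C)(C)[Si](C)(C)Cl
Why: Silyl ether formation at the primary and secondary hydroxyls (two equivalents of TBSCl are taken up); the tertiary α-hydroxy-lactone OH (future furanone oxygen on C10) is too hindered to react.

Step 8
Reactants: 12 (3R,4R,5R)-4-(TBSO)-5-(TBSOCH2)-3-hydroxy-3-methyloxolan-2-one; 13 2-methylbut-1-en-3-yne
Product: 15 (3R,4R,5R)-4-(TBSO)-5-(TBSOCH2)-3-methyl-2-(3-methylbut-3-en-1-yn-1-yl)oxolane-2,3-diol (anomer mixture), via lithium 3-methylbut-3-en-1-yn-1-ide 14 (not isolated)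
Conditions: 13 (3.2 equiv), n-BuLi (3.0 equiv), THF, −78 °C; then 12, −78 → −40 °C; sat. aq NH4Cl
Reagents that add atoms: none
Why: Acetylide addition to the lactone carbonyl stops at the lactol because the lithium hemiketal is stable at low temperature (one equivalent of acetylide is spent on the free OH); the C9 and C10 stereocentres are not touched.

Step 9
Reactants: 15 (3R,4R,5R)-4-(TBSO)-5-(TBSOCH2)-3-methyl-2-(3-methylbut-3-en-1-yn-1-yl)oxolane-2,3-diol (anomer mixture)
Product: 17 (2R)-2-[(1R,2R)-1,3-bis(TBSO)-2-hydroxypropyl]-2-methyl-5-(prop-1-en-2-yl)furan-3(2H)-one, via open-chain α′-hydroxy ynone 16 (not isolated)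
Conditions: Ph3PAuCl (5 mol %), AgOTf (5 mol %), toluene, rt
Reagents that add atoms: none
Why: Gold(I)-catalysed 5-endo-dig cycloisomerisation of the ring-opened α′-hydroxy ynone (tertiary C10–OH onto the alkyne) gives the 3(2H)-furanone; no bond to C10 breaks, so its configuration is retained.

Step 10
Reactants: 17 (2R)-2-[(1R,2R)-1,3-bis(TBSO)-2-hydroxypropyl]-2-methyl-5-(prop-1-en-2-yl)furan-3(2H)-one
Product: 18 (2R)-2-[(1R,2R)-1-(TBSO)-2,3-dihydroxypropyl]-2-methyl-5-(prop-1-en-2-yl)furan-3(2H)-one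
Conditions: HF·pyridine, pyridine, THF, 0 °C
Reagents that add atoms: none
Why: Selective desilylation; the primary TBS ether is cleaved much faster than the hindered secondary one next to the quaternary carbon.

Step 11
Reactants: 18 (2R)-2-[(1R,2R)-1-(TBSO)-2,3-dihydroxypropyl]-2-methyl-5-(prop-1-en-2-yl)furan-3(2H)-one
Product: 19 (2S)-2-(TBSO)-2-[(2R)-2-methyl-3-oxo-5-(prop-1-en-2-yl)-2,3-dihydrofuran-2-yl]acetaldehyde
Conditions: NaIO4 (1.5 equiv), THF/pH 7 buffer, 0 °C → rt
Reagents that add atoms: none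
Why: Malaprade glycol cleavage unmasks the C8 aldehyde under neutral conditions that do not epimerise the α-silyloxy centre (C9).

Step 12
Reactants: 19 (2S)-2-(TBSO)-2-[(2R)-2-methyl-3-oxo-5-(prop-1-en-2-yl)-2,3-dihydrofuran-2-yl]acetaldehyde; 10 (5R)-3-(bromomethyl)-5-[(1E)-prop-1-en-1-yl]furan-2(5H)-one
Product: 21 (4R,5R)-4-{(1R,2R)-2-(TBSO)-1-hydroxy-2-[(2R)-2-methyl-3-oxo-5-(prop-1-en-2-yl)-2,3-dihydrofuran-2-yl]ethyl}-3-methylidene-5-[(1E)-prop-1-en-1-yl]oxolan-2-one, via allylzinc bromide 20 (not isolated)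
Conditions: Zn dust (3 equiv), THF/sat. aq NH4Cl (2:1), 0 °C → rt
Reagents that add atoms: none
Why: Zinc Barbier allylation; the allylzinc reacts SE2′ through the butenolide β-carbon anti to the C6 propenyl group (C7 trans to C6, exocyclic methylene unveiled), and the Zimmerman–Traxler chair of the ring-constrained E-type allyl unit plus Felkin–Anh addition anti to the α-OTBS group (a matched pair) are expected to set C8 as the (R)-carbinol, the C8 epimer of the target.

Step 13
Reactants: 21 (4R,5R)-4-{(1R,2R)-2-(TBSO)-1-hydroxy-2-[(2R)-2-methyl-3-oxo-5-(prop-1-en-2-yl)-2,3-dihydrofuran-2-yl]ethyl}-3-methylidene-5-[(1E)-prop-1-en-1-yl]oxolan-2-one; 22 3-methylbutanoic acid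
Product: 23 (1S,2R)-2-(TBSO)-2-[(2R)-2-methyl-3-oxo-5-(prop-1-en-2-yl)-2,3-dihydrofuran-2-yl]-1-{(2R,3S)-4-methylidene-5-oxo-2-[(1E)-prop-1-en-1-yl]oxolan-3-yl}ethyl 3-methylbutanoate
Conditions: PPh3 (3 equiv), DIAD (3 equiv), toluene, 0 °C → rt
Reagents that add atoms: none
Why: Mitsunobu esterification displaces the C8 oxyphosphonium by isovalerate with inversion, giving the required 8S ester; the C9 silyl ether cannot participate, so no acyloxonium scrambling occurs.

Step 14
Reactants: 23 (1S,2R)-2-(TBSO)-2-[(2R)-2-methyl-3-oxo-5-(prop-1-en-2-yl)-2,3-dihydrofuran-2-yl]-1-{(2R,3S)-4-methylidene-5-oxo-2-[(1E)-prop-1-en-1-yl]oxolan-3-yl}ethyl 3-methylbutanoate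
Product: 24 (1S,2R)-2-hydroxy-2-[(2R)-2-methyl-3-oxo-5-(prop-1-en-2-yl)-2,3-dihydrofuran-2-yl]-1-{(2R,3S)-4-methylidene-5-oxo-2-[(1E)-prop-1-en-1-yl]oxolan-3-yl}ethyl 3-methylbutanoate
Conditions: HF·pyridine, pyridine, THF, 0 °C → rt
Reagents that add atoms: none
Why: Fluoride desilylation under buffered, slightly acidic conditions frees the C9 hydroxyl without base-induced migration of the neighbouring isovalerate.

Step 15
Reactants: 24 (1S,2R)-2-hydroxy-2-[(2R)-2-methyl-3-oxo-5-(prop-1-en-2-yl)-2,3-dihydrofuran-2-yl]-1-{(2R,3S)-4-methylidene-5-oxo-2-[(1E)-prop-1-en-1-yl]oxolan-3-yl}ethyl 3-methylbutanoate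
Product: 25 (1S,2R)-2-(acetyloxy)-2-[(2R)-2-methyl-3-oxo-5-(prop-1-en-2-yl)-2,3-dihydrofuran-2-yl]-1-{(2R,3S)-4-methylidene-5-oxo-2-[(1E)-prop-1-en-1-yl]oxolan-3-yl}ethyl 3-methylbutanoate
Conditions: Ac2O, DMAP (cat.), pyridine, CH2Cl2, 0 °C → rt
Reagents that add atoms: acetic anhydride, CC(=O)OC(C)=O
Why: DMAP-catalysed acetylation of the only free hydroxyl; no stereocentre is affected.

Step 16
Reactants: 25 (1S,2R)-2-(acetyloxy)-2-[(2R)-2-methyl-3-oxo-5-(prop-1-en-2-yl)-2,3-dihydrofuran-2-yl]-1-{(2R,3S)-4-methylidene-5-oxo-2-[(1E)-prop-1-en-1-yl]oxolan-3-yl}ethyl 3-methylbutanoate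
Product: 26 (6R,7S,8S,9R,10R)-9-acetoxy-8-(3-methylbutanoyloxy)-1-oxo-3,10-epoxygermacra-2,4Z,11(13)-trien-12,6-olide (the target)
Conditions: Hoveyda–Grubbs II (2 × 10 mol %), 1,4-benzoquinone (cat.), toluene (1 mM), 100 °C, Ar sparge
Reagents that add atoms: none
Why: Ring-closing metathesis; the catalyst loads at the propenyl group and closes onto the isopropenyl group to give the trisubstituted C4=C5 olefin, which can only be Z in the nine-membered oxa-bridged ring, while the electron-poor exocyclic methylene is a spectator and no stereocentre is touched.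

## Compound list

1 | diethyl malonate | CCOC(=O)CC(=O)OCC | starting material
2 | formaldehyde | C=O | starting material
3 | diethyl 2,2-bis(hydroxymethyl)malonate | CCOC(=O)C(CO)(CO)C(=O)OCC | intermediate
4 | 2-(bromomethyl)prop-2-enoic acid | C=C(CBr)C(=O)O | intermediate
5 | (E)-but-2-enal | C/C=C/C=O | starting material
6 | vinylmagnesium bromide | C=C[Mg]Br | starting material
7 | rac-(4E)-hexa-1,4-dien-3-ol | C=CC(O)/C=C/C | intermediate
8 | (3S,4E)-hexa-1,4-dien-3-ol | C=C[C@H](O)/C=C/C | intermediate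
9 | (3S,4E)-hexa-1,4-dien-3-yl 2-(bromomethyl)prop-2-enoate | C=C[C@H](OC(=O)C(=C)CBr)/C=C/C | intermediate
10 | (5R)-3-(bromomethyl)-5-[(1E)-prop-1-en-1-yl]furan-2(5H)-one | O=C1O[C@H](/C=C/C)C=C1CBr | intermediate
11 | 2-C-methyl-D-ribono-1,4-lactone | O=C1[C@](C)(O)[C@H](O)[C@@H](CO)O1 | starting material
12 | (3R,4R,5R)-4-(TBSO)-5-(TBSOCH2)-3-hydroxy-3-methyloxolan-2-one | O=C1[C@](C)(O)[C@H](O[Si](C)(C)C(C)(C)C)[C@@H](CO[Si](C)(C)C(C)(C)C)O1 | intermediate
13 | 2-methylbut-1-en-3-yne | C=C(C)C#C | starting material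
14 | lithium 3-methylbut-3-en-1-yn-1-ide | C=C(C)C#C[Li] | intermediate (not isolated)
15 | (3R,4R,5R)-4-(TBSO)-5-(TBSOCH2)-3-methyl-2-(3-methylbut-3-en-1-yn-1-yl)oxolane-2,3-diol (anomer mixture) | OC1(C#CC(C)=C)[C@](C)(O)[C@H](O[Si](C)(C)C(C)(C)C)[C@@H](CO[Si](C)(C)C(C)(C)C)O1 | intermediate
16 | (6R,7R,8R)-7,9-bis(TBSO)-6,8-dihydroxy-2,6-dimethylnon-1-en-3-yn-5-one | C=C(C)C#CC(=O)[C@](C)(O)[C@H](O[Si](C)(C)C(C)(C)C)[C@H](O)CO[Si](C)(C)C(C)(C)C | intermediate (not isolated)
17 | (2R)-2-[(1R,2R)-1,3-bis(TBSO)-2-hydroxypropyl]-2-methyl-5-(prop-1-en-2-yl)furan-3(2H)-one | C=C(C)C1=CC(=O)[C@](C)(O1)[C@H](O[Si](C)(C)C(C)(C)C)[C@H](O)CO[Si](C)(C)C(C)(C)C | intermediate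
18 | (2R)-2-[(1R,2R)-1-(TBSO)-2,3-dihydroxypropyl]-2-methyl-5-(prop-1-en-2-yl)furan-3(2H)-one | C=C(C)C1=CC(=O)[C@](C)(O1)[C@H](O[Si](C)(C)C(C)(C)C)[C@H](O)CO | intermediate
19 | (2S)-2-(TBSO)-2-[(2R)-2-methyl-3-oxo-5-(prop-1-en-2-yl)-2,3-dihydrofuran-2-yl]acetaldehyde | C=C(C)C1=CC(=O)[C@](C)(O1)[C@H](O[Si](C)(C)C(C)(C)C)C=O | intermediate
20 | {[(5R)-2-oxo-5-[(1E)-prop-1-en-1-yl]-2,5-dihydrofuran-3-yl]methyl}zinc bromide | O=C1O[C@H](/C=C/C)C=C1C[Zn]Br | intermediate (not isolated)
21 | (4R,5R)-4-{(1R,2R)-2-(TBSO)-1-hydroxy-2-[(2R)-2-methyl-3-oxo-5-(prop-1-en-2-yl)-2,3-dihydrofuran-2-yl]ethyl}-3-methylidene-5-[(1E)-prop-1-en-1-yl]oxolan-2-one | C=C1C(=O)O[C@H](/C=C/C)[C@H]1[C@@H](O)[C@@H](O[Si](C)(C)C(C)(C)C)[C@@]2(C)OC(C(C)=C)=CC2=O | intermediate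
22 | 3-methylbutanoic acid | CC(C)CC(=O)O | starting material
23 | (1S,2R)-2-(TBSO)-2-[(2R)-2-methyl-3-oxo-5-(prop-1-en-2-yl)-2,3-dihydrofuran-2-yl]-1-{(2R,3S)-4-methylidene-5-oxo-2-[(1E)-prop-1-en-1-yl]oxolan-3-yl}ethyl 3-methylbutanoate | C=C1C(=O)O[C@H](/C=C/C)[C@H]1[C@H](OC(=O)CC(C)C)[C@@H](O[Si](C)(C)C(C)(C)C)[C@@]2(C)OC(C(C)=C)=CC2=O | intermediate
24 | (1S,2R)-2-hydroxy-2-[(2R)-2-methyl-3-oxo-5-(prop-1-en-2-yl)-2,3-dihydrofuran-2-yl]-1-{(2R,3S)-4-methylidene-5-oxo-2-[(1E)-prop-1-en-1-yl]oxolan-3-yl}ethyl 3-methylbutanoate | C=C1C(=O)O[C@H](/C=C/C)[C@H]1[C@H](OC(=O)CC(C)C)[C@@H](O)[C@@]2(C)OC(C(C)=C)=CC2=O | intermediate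
25 | (1S,2R)-2-(acetyloxy)-2-[(2R)-2-methyl-3-oxo-5-(prop-1-en-2-yl)-2,3-dihydrofuran-2-yl]-1-{(2R,3S)-4-methylidene-5-oxo-2-[(1E)-prop-1-en-1-yl]oxolan-3-yl}ethyl 3-methylbutanoate (seco-diene) | C=C1C(=O)O[C@H](/C=C/C)[C@H]1[C@H](OC(=O)CC(C)C)[C@@H](OC(C)=O)[C@@]2(C)OC(C(C)=C)=CC2=O | intermediate
26 | (6R,7S,8S,9R,10R)-9-acetoxy-8-(3-methylbutanoyloxy)-1-oxo-3,10-epoxygermacra-2,4Z,11(13)-trien-12,6-olide | C=C1C(=O)O[C@@H]2/C=C(/C)C3=CC(=O)[C@](C)(O3)[C@H](OC(C)=O)[C@@H](OC(=O)CC(C)C)[C@@H]12 | target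

## Step count

Total steps: 16 (acid branch 1–2, butenolide branch 3–6, furanone branch 7–11, common 12–16).
Longest linear sequence: 10 steps (7–16), which is 10/16 of the total.

## Steps most likely to fail, with fallbacks

(a) Step 16, the ring-closing metathesis. It must form a trisubstituted olefin from an electron-poor 1,1-disubstituted alkene inside a strained nine-membered oxa-bridged ring, on a fully acylated substrate. The fallback closes the ring earlier, on the less encumbered Barbier adduct with a free C8 hydroxyl and the opposite C8 configuration. It sets out from 21: Hoveyda–Grubbs II in hot dilute toluene gives the macrocyclic 8-epi alcohol F1. Mitsunobu reaction of this with 22 (PPh3, DIAD) gives the macrocyclic 9-O-TBS 8-isovalerate F2. HF·pyridine then gives the macrocyclic 9-deacetyl alcohol F3. Acetylation (Ac2O, DMAP) comes back to the route at 26.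

(b) Step 13, the Mitsunobu inversion. The C8 alcohol is flanked by the lactone ring carbon and a silyloxy carbon next to a quaternary centre, and isovaleric acid is a weak pronucleophile, so retention through an acyloxyphosphonium, elimination toward C7 or phosphine addition to the methylene lactone are possible. The fallback separates activation from displacement. It sets out from 21: ClCH2SO2Cl and pyridine in CH2Cl2 at 0 °C give the C8 chloromethanesulfonate F4. SN2 displacement by the carboxylate of 22 (22, Cs2CO3, 18-crown-6, toluene, 60 °C) inverts C8 and comes back at 23.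

(c) Step 9, the gold cycloisomerisation. The substrate rests as a lactol, and gold may instead trigger Meyer–Schuster-type chemistry of the propargylic hemiketal or react at the conjugated enyne. The fallback is a conjugate addition followed by addition–elimination, without a π-acid. It sets out from 15: diethylamine in ethanol at rt adds to the ring-opened ynone to give the β-diethylamino enone F5. Dilute aqueous acetic acid in THF then lets the tertiary C10 hydroxyl displace the amine by 5-exo addition–elimination, coming back at 17.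

## Further compounds

F1 | step 16 | macrocyclic 8-epi alcohol (ring-closed 21; 8R-hydroxy, 9-O-TBS) | C=C1C(=O)O[C@@H]2/C=C(/C)C3=CC(=O)[C@](C)(O3)[C@H](O[Si](C)(C)C(C)(C)C)[C@H](O)[C@@H]12
F2 | step 16 | macrocyclic 9-O-TBS 8-isovalerate (9-deacetyl-9-O-TBS target) | C=C1C(=O)O[C@@H]2/C=C(/C)C3=CC(=O)[C@](C)(O3)[C@H](O[Si](C)(C)C(C)(C)C)[C@@H](OC(=O)CC(C)C)[C@@H]12
F3 | step 16 | macrocyclic 9-deacetyl alcohol (9-hydroxy, 8-isovalerate) | C=C1C(=O)O[C@@H]2/C=C(/C)C3=CC(=O)[C@](C)(O3)[C@H](O)[C@@H](OC(=O)CC(C)C)[C@@H]12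
F4 | step 13 | C8 chloromethanesulfonate of 21 | C=C1C(=O)O[C@H](/C=C/C)[C@H]1[C@@H](OS(=O)(=O)CCl)[C@@H](O[Si](C)(C)C(C)(C)C)[C@@]2(C)OC(C(C)=C)=CC2=O
F5 | step 9 | β-diethylamino enone (diethylamine adduct of ynone 16) | C=C(C)C(=CC(=O)[C@](C)(O)[C@H](O[Si](C)(C)C(C)(C)C)[C@H](O)CO[Si](C)(C)C(C)(C)C)N(CC)CC
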